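**The trap.** It is tempting to read the ratio of D to Z off the charge of X. At the last readings, maple, charged with 1.4 equiv of X, shows 0.477, and alder, charged with 2.2 equiv, shows 0.481, although alder's charge of X is larger.

| flask | J | G | X | remark | time |
|---|---|---|---|---|---|
| maple | 0.21 M | 1.2 equiv | 1.4 equiv | run made earlier |  |
| alder | 0.21 M | 1.2 equiv | 2.2 equiv | run made earlier |  |
| ash | 0.10 M | 1.2 equiv | 1 equiv | run made earlier |  |
| flask | 0.21 M | 1.20 equiv | 1.00 equiv |  | 2.5 d |

- maple (time / h: D / %, Z / %): 3.00: 2.1, 3.9; 10.0: 4.1, 10.0; 15.0: 6.6, 12.5; 25.0: 8.0, 17.1; 40.0: 9.2, 20.1; 50.0: 10.5, 22.0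
- alder (time / h: D / %, Z / %): 4.00: 2.2, 5.3; 6.00: 2.5, 6.4; 10.0: 3.7, 9.3; 20.0: 6.4, 13.9; 30.0: 7.2, 16.3; 50.0: 9.0, 18.7
- ash (time / h: D / %, Z / %): 4.00: 0.9, 2.7; 8.00: 2.0, 4.1; 15.0: 3.6, 7.1; 25.0: 5.4, 10.1; 50.0: 7.4, 15.9

(each reading ± 0.3 percentage points)

- the numbers in the tables scatter with a standard deviation of 0.3 percentage points
- reactions considered so far: J <-> X; J + G -> D; G + X -> Z; G <-> L

- ratio of D to Z at 30 min
- ratio of D to Z at 2.5 d

**Plateau ratio.** I replace the curve of D over Z by one level. Averaging that ratio over the last readings of maple, alder and ash gives a reading of 0.475, which I call the plateau ratio. The usual name for such a charge-blind ratio is Curtin–Hammett control.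

**The curve.** If a ratio started at the plateau for equal J and X and followed the charge, alder would begin near 0.216. At 4.00 h alder already reads 0.415, higher than that, so I put its knee before that reading. This flask starts at the [X]/[J] of ash, so I draw no knee. The check is ash: its ratio reads 0.333 at 4.00 h, where D is 0.9 % with a scatter of 0.3 percentage points, and 0.535 at 25.0 h, with no trend I can separate from the scatter. My line therefore stays at 0.475 at both 30 min and 2.5 d.

**The forecast.** The forecast gives 0.55 (0.42 to 0.85) at 30 min, above my line, since “the flask may not have equilibrated”. At 2.5 d it gives 0.47 (0.43 to 0.51).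

**The result.** The flask gives 0.464 at 30 min and 0.495 at 2.5 d, so the forecast's early figure stands too high and its late one is within its range. Backward turnover between J and X comes to 99.2 % of the forward one. Multiplied into the 24.7 % of Z at 2.50 d, the plateau ratio reckons D at 11.7 %, and this flask holds 12.2 %.

    J ⇌ X (K = 0.933, k = 7.84 × 10⁻⁵ s⁻¹)
    J + G → D (k = 1.32 × 10⁻⁵ M⁻¹ s⁻¹)
    G + X → Z (k = 2.88 × 10⁻⁵ M⁻¹ s⁻¹)
    G ⇌ L (K = 1.83, k = 3.41 × 10⁻⁶ s⁻¹)

**Second flask.** With 2.50 equiv of X and the other charges as here, the plateau ratio over the charge gives 0.190 at 30 min, and the plateau gives 0.475 at 2.5 d. The neighbour computes to 0.213 and 0.451.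

(The runs stem from a simulated flask for an exercise; the scatter is artificial.)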